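Assumption: 4-methylfuran-3-carboxylic acid, (E)-2-bromobut-2-ene, (E)-oct-2-enal and (−)-B-allyldiisopinocampheylborane (pentane solution) are taken as purchasable. Eremophilane numbering is used (C1–C10 ring carbons, C11–C13 on C7, C14 = methyl on C5, C15 = methyl on C4; β = the face of C14; "furanoeremophilane" = 3,4a,5-trimethyl-4,4a,5,6,7,8,8a,9-octahydronaphtho[2,3-b]furan).

## The problem

The target is a cis-fused eremophilane (10βH, angular C14 methyl on quaternary C5) with five contiguous stereocentres from C3 through C4, C5 and C10 to C9: 3α-acyloxy, 4β-methyl, 5β-methyl, 10β-H and 9β-OH (3R,4R,5R,9R,10S). The hardest element is the C4/C5 pair: two vicinal cis methyl groups, one on a quaternary ring-fusion carbon, flanked by the C3 oxygen (trans to C15) and the cis ring-fusion hydrogen. Once C5 is quaternary these centres cannot be corrected by equilibration, so their relative configuration has to be written in one event. Ring B holds an α-ketol (C9–OH/C8=O) next to a tetrasubstituted C7=C11 alkene whose hydroxymethyl group (C12) is Z to the ketone; this Z-γ-hydroxy-enone closes to a hemiketal and loses water to a furan with acid, and the ketol can epimerise or transpose with base. The (2E,4E,6E)-5-methyldodecatrienoate on O-3 does not survive hydrogenation, radical chain reduction, strong hydride reagents or strong base, and free 9- and 12-hydroxyls would compete in acylation, so the ester must go on late but before ring B is unveiled. The enabling feature is that C7, C8, C11, C12, C13 and the oxygens on C8 and C12 are, one oxidation step down, a 2,3-fused 4-methylfuran. This flat two-atom spacer (C7=C8) holds C6 and C9 syn, so a C6 acyl group carrying the C4=C5 alkene with C14 and C15 cis (a tigloyl unit) and a C9 carbinol carrying the C10=C1–C2=C3–O diene are pre-organised for an intramolecular [4+2] that forms C3–C4 and C5–C10, closing ring A and ring B together. In that event the alkene geometries fix C3, C4, C5 and C10 relative to each other, and the C9 carbinol, the only reagent-made stereocentre, fixes their absolute sense.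

## Retrosynthesis

**Ring B last (33 ⇐ 32 ⇐ 31).** The C8 ketone and the C12 alcohol are traced back to the ring oxygen of furan 31. Oxidative opening of the C8–O–C12 unit gives keto-enal 32, whose C7=C11 geometry is dictated by the ring, and aldehyde-selective reduction gives 33. An aldol/dehydration or olefination at C7 would leave the Z geometry uncontrolled, and the furan also hides the ketol and enone through the radical, hydride and acylation steps. The forward steps must oxidise the furan beside the trienoate (directed by the 9-hydroxyl) and reduce an aldehyde beside a conjugated ketone.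

**Ester bond and C9 (31 ⇐ 29 ⇐ 28 ⇐ 19 + 26).** The acyl C–O bond is cut where O-3 is the only free hydroxyl, giving alcohol 19 and acid 26. C9 is carried as the 9α epimer because that is what the cycloaddition is expected to deliver (next but one paragraph). It is inverted at 29 by SN2 displacement from the convex β face, which gives the natural 9β-hydroxyl of 31. The esterification must not isomerise the triene, and the inversion must be clean at a furylic carbinol.

**Trimming the cycloadduct (19 ⇐ 18 ⇐ 15 ⇐ 14).** Three things separate 19 from cycloadduct 14: the C6 carbonyl (the activating group), the C1=C2 alkene and the two different silyl ethers. The C6 oxygen is the price of activation; it is removed by radical deoxygenation because ionic reduction would ionise the furylic C9–O bond.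

**Key disconnection (14 ⇐ 13 ⇐ 12).** C3–C4 and C5–C10 are cut as a retro-Diels–Alder in ring A, which also opens ring B because the furan is the tether. Cutting C1–C10 and C4–C5 instead (ring B as dienophile) would set C15 trans to C14 by the endo rule; this cut keeps the two methyls cis through the (E)-tigloyl geometry. Triene 13 has one stereocentre and no ring besides the furan; 14 has five stereocentres and the whole tricyclic core. The forward reaction needs cis fusion (C6 carbonyl endo), facial control by C9 and chemoselective enolisation of enal 12.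

**Precursor assembly (12 ⇐ 10 + 11; 10 ⇐ 7 + 8; 7 ⇐ 6 ⇐ 5 ⇐ 3 ⇐ 1).** C1=C2 comes from cross-metathesis of 10 with crotonaldehyde 11. The C5–C6 bond comes from acylation of vinyllithium 9 (from bromide 8) with amide 7. The C9–C10 bond and the C9 stereocentre come from asymmetric allylation of aldehyde 5 (giving 6, silylated to 7). The C8–C9 bond comes from amide-directed metalation and formylation of 3, made from acid 1. Each cut removes one purchasable C1–C4 piece; the only demanding requirements are the allylation selectivity and addition to a flanked amide.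

**Side chain (26 ⇐ 25 ⇐ 23 + 24; 23 ⇐ 21 ⇐ 20).** The C3–C4 bond of the acid is cut as a Heck coupling of dienyl iodide 23 with ethyl acrylate 24. The trisubstituted (E)-alkene of 23 comes from methyl and iodine added across the alkyne of enyne 21, which is one carbon more than enal 20. Carbometalation is chosen over a ketone olefination because it fixes the 4E geometry.

## Roads not taken

**Alternative 1: Robinson annulation.** Cut C5–C6 and C9–C10. Michael addition of the more substituted enolate of ring-A ketone A1 to methyl vinyl ketone and aldol condensation would give octalone A2 (a 3-silyloxy-eremophil-9-en-8-one lacking C11–C13). This is the route most chemists would draw first. It is weaker here for three reasons: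
- The cis C14/C15 relation rests on the facial preference of an enolate alkylation next to one methyl group, and A1 itself needs an enantioselective synthesis.
- C10 and C9 are set afterwards in separate operations: a face-selective hydrogenation of the C9=C10 enone and an extra oxygenation.
- The C7=C11 alkene would come from an aldol/dehydration with no control of the Z geometry.

The chosen plan writes C3, C4, C5 and C10 in one stereospecific event and takes the Z alkene from a ring.

**Alternative 2: quinone Diels–Alder.** Cut C1–C10 and C4–C5. 2-Methoxy-5-methyl-1,4-benzoquinone as ring B and the (Z)-silyl dienol ether A3 of pent-1-en-3-one as C1–C4 would give adduct A4 in one step, with the cis fusion, the quaternary C5 and oxygen on C3, C8 and C9. It was set aside on mechanistic grounds: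
- In the endo transition state the outside methyl of A3 ends up trans to the angular methyl, so A4 has the wrong C4 configuration; C15 would then depend on an unpredictable equilibration next to the C3 ketone.
- The new C4–C5 bond joins two methyl-bearing carbons intermolecularly.
- C10 lies next to the C9 carbonyl and can epimerise to the trans-fused series.
- The extra C6 oxygen must be removed, and C7 still has to receive C11–C13 with Z control.
- Enantiocontrol would need a chiral Lewis acid whose binding site also decides the regiochemistry.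

**Alternative 3: enolate alkylation and Friedel–Crafts closure.** Cut C5–C6 and C8–C9. Alkylation of the thermodynamic enolate of A1 with 3-(bromomethyl)-4-methylfuran A5 would give ketone A6; one-carbon homologation would give aldehyde A7, which closes onto the furan α-carbon under acid. The route is convergent, but every stereocentre is set separately: ring A must be made enantiopure first, the quaternary centre depends on a regio- and face-selective alkylation, C10 is an epimerisable aldehyde α-carbon, and the closure gives an ionisable furyl carbinol with no control of C9. It is also longer than the chosen route.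

Key step: step 7

## Route

Step 1
Reactants: 1 4-methylfuran-3-carboxylic acid
Product: 3 (4-methylfuran-3-yl)(morpholin-4-yl)methanone, via 4-methylfuran-3-carbonyl chloride 2 (not isolated)
Conditions: (COCl)2, DMF (cat.), CH2Cl2, 0 °C to rt; then morpholine, Et3N, 0 °C
Reagents that add atoms: morpholine, C1COCCN1
Why: Acid chloride formation and amidation; the morpholine amide serves as directing group for metalation at C8 and as an acyl donor that stops at the ketone stage in step 5.

Step 2
Reactants: 3 (4-methylfuran-3-yl)(morpholin-4-yl)methanone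
Product: 5 4-methyl-3-(morpholine-4-carbonyl)furan-2-carbaldehyde, via furan-2-ylmagnesium chloride 4 (not isolated)
Conditions: TMPMgCl·LiCl, THF, −30 °C; DMF, −30 to 0 °C; aq. NH4Cl
Reagents that add atoms: N,N-dimethylformamide, CN(C)C=O
Why: Amide-directed magnesiation at the furan α-position next to the amide (C8), then formylation; the other α-hydrogen (C12–H) is not ortho to the directing group and is less acidic.

Step 3
Reactants: 5 4-methyl-3-(morpholine-4-carbonyl)furan-2-carbaldehyde
Product: 6 {2-[(1S)-1-hydroxybut-3-en-1-yl]-4-methylfuran-3-yl}(morpholin-4-yl)methanone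
Conditions: (−)-Ipc2B(allyl), Et2O, −78 °C; then NaOH, H2O2, 0 °C to rt
Reagents that add atoms: (−)-B-allyldiisopinocampheylborane, C=CCB([C@@H]1C[C@@H]2C[C@H]([C@H]1C)C2(C)C)[C@@H]1C[C@@H]2C[C@H]([C@H]1C)C2(C)C
Why: Brown allylboration through a chair six-membered transition state; the (+)-α-pinene-derived reagent is the one that gives (S)-1-arylbut-3-en-1-ols, so C9 is set as (S), the only reagent-controlled stereocentre of the route.

Step 4
Reactants: 6 {2-[(1S)-1-hydroxybut-3-en-1-yl]-4-methylfuran-3-yl}(morpholin-4-yl)methanone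
Product: 7 {2-[(1S)-1-(tert-butyldimethylsilyloxy)but-3-en-1-yl]-4-methylfuran-3-yl}(morpholin-4-yl)methanone
Conditions: TBSCl, imidazole, DMF, rt
Reagents that add atoms: tert-butyldimethylsilyl chloride, C[Si](C)(Cl)C(C)(C)C
Why: Standard silylation; the bulky silyl ether later steers the cycloaddition and is inert to the organolithium, hydride and radical steps.

Step 5
Reactants: 7 {2-[(1S)-1-(tert-butyldimethylsilyloxy)but-3-en-1-yl]-4-methylfuran-3-yl}(morpholin-4-yl)methanone; 8 (E)-2-bromobut-2-ene
Product: 10 (2E)-1-{2-[(1S)-1-(tert-butyldimethylsilyloxy)but-3-en-1-yl]-4-methylfuran-3-yl}-2-methylbut-2-en-1-one, via (Z)-but-2-en-2-yllithium 9 (not isolated)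
Conditions: 8, t-BuLi (2 equiv), Et2O, −78 °C; then 7, THF, −78 to −20 °C; aq. NH4Cl
Reagents that add atoms: none
Why: Bromine–lithium exchange with retention of alkene geometry, then addition to the morpholine amide, whose tetrahedral adduct holds until work-up (ketone synthesis from a tertiary amide); the (E)-geometry with C14 and C15 cis is what becomes the cis-dimethyl pair.

Step 6
Reactants: 10 (2E)-1-{2-[(1S)-1-(tert-butyldimethylsilyloxy)but-3-en-1-yl]-4-methylfuran-3-yl}-2-methylbut-2-en-1-one; 11 (E)-but-2-enal
Product: 12 (2E,5S)-5-(tert-butyldimethylsilyloxy)-5-{4-methyl-3-[(2E)-2-methylbut-2-enoyl]furan-2-yl}pent-2-enal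
Conditions: 11 (excess), second-generation Hoveyda–Grubbs catalyst (cat.), CH2Cl2, 40 °C
Reagents that add atoms: none
Why: Olefin cross-metathesis of a terminal alkene with an enal gives the (E)-enal; the trisubstituted, electron-poor tigloyl alkene and the furan do not take part.

Step 7
Reactants: 12 (2E,5S)-5-(tert-butyldimethylsilyloxy)-5-{4-methyl-3-[(2E)-2-methylbut-2-enoyl]furan-2-yl}pent-2-enal
Product: 14 9α-(tert-butyldimethylsilyloxy)-3α-(triethylsilyloxy)-10βH-furanoeremophil-1-en-6-one, via dienyl triethylsilyl ether 13 (not isolated)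
Conditions: Et3SiOTf, Et3N, toluene, −78 to 0 °C; filtration under argon; then toluene (high dilution), BHT, 150 °C, sealed tube
Reagents that add atoms: triethylsilyl trifluoromethanesulfonate, CC[Si](CC)(CC)OS(=O)(=O)C(F)(F)F
Why: Soft enolisation of the enal (s-trans conformer, γ-deprotonation at C10) gives the (1E,3E)-1-silyloxydiene 13, which undergoes a thermal concerted intramolecular Diels–Alder reaction with the furyl tigloyl ketone, the reaction type known for 1,7,9-decatrien-3-ones in which the activating carbonyl lies inside the tether. Ring A closes as the cycloadduct ring (six-membered, bonds C3–C4 and C5–C10 formed suprafacially on both partners) and ring B as the tether ring (six-membered, fused mode; the bridged mode would need a seven-membered ring through the furan). C4 and C5: the cis-dimethyl relation is the (E)-geometry of the tigloyl alkene carried over stereospecifically. C10: the transition state with the C6 carbonyl endo and the C14 methyl exo (the alternative puts C14 under the diene) makes H-10 cis to C14, the cis ring fusion. C3: the silyloxy group is the outside substituent of the (E)-enol ether and ends up cis to H-4, that is trans to C15. Absolute sense: in the endo transition state ring B is a half-chair with the diene axial, and the tert-butyldimethylsilyloxy group on C9 takes the pseudo-equatorial position anti to the forming C5–C10 bond, away from a 1,3-diaxial contact with C14; this places O-9 trans to H-10, which is why C9 is introduced as (S) and inverted in step 19. The selectivity needed before the cycloaddition is silylation of the enal and not of the furyl ketone, secured by the higher reactivity of the aldehyde towards one equivalent of silyl triflate at −78 °C. No Lewis acid is used, because the tether imposes a regiochemistry opposite to the polar preference of a 1-silyloxydiene and an ionic Mukaiyama–Michael path would join C10 to C4.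

Step 8
Reactants: 14 9α-(tert-butyldimethylsilyloxy)-3α-(triethylsilyloxy)-10βH-furanoeremophil-1-en-6-one
Product: 15 9α-(tert-butyldimethylsilyloxy)-3α-(triethylsilyloxy)-10βH-furanoeremophilan-6-one
Conditions: H2 (1 atm), RhCl(PPh3)3 (cat.), benzene–EtOH, rt
Reagents that add atoms: none
Why: Homogeneous hydrogenation of the only disubstituted alkene; the furan, the ketone and the allylic C3–O bond (no hydrogenolysis with this catalyst) are left alone.

Step 9
Reactants: 15 9α-(tert-butyldimethylsilyloxy)-3α-(triethylsilyloxy)-10βH-furanoeremophilan-6-one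
Product: 16 9α-(tert-butyldimethylsilyloxy)-3α-(triethylsilyloxy)-10βH-furanoeremophilan-6-ol (either C6 epimer)
Conditions: LiAlH4, THF, −78 to 0 °C
Reagents that add atoms: none
Why: Hydride reduction of the hindered furyl ketone; the C6 configuration is irrelevant because the oxygen is removed, and both silyl ethers are inert.

Step 10
Reactants: 16 9α-(tert-butyldimethylsilyloxy)-3α-(triethylsilyloxy)-10βH-furanoeremophilan-6-ol
Product: 17 O-[9α-(tert-butyldimethylsilyloxy)-3α-(triethylsilyloxy)-10βH-furanoeremophilan-6-yl] S-methyl dithiocarbonate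
Conditions: NaH, imidazole (cat.), THF, 0 °C; CS2; MeI, rt
Reagents that add atoms: carbon disulfide, S=C=S; iodomethane, CI
Why: Xanthate formation, the first half of a Barton–McCombie deoxygenation; C5 is quaternary, so Chugaev elimination is not possible.

Step 11
Reactants: 17 O-[9α-(tert-butyldimethylsilyloxy)-3α-(triethylsilyloxy)-10βH-furanoeremophilan-6-yl] S-methyl dithiocarbonate
Product: 18 9α-(tert-butyldimethylsilyloxy)-3α-(triethylsilyloxy)-10βH-furanoeremophilane
Conditions: Bu3SnH, AIBN (cat.), toluene, 110 °C
Reagents that add atoms: none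
Why: Barton–McCombie radical deoxygenation through the furylmethyl-type C6 radical; a radical method is chosen because ionic reduction would ionise the furylic C9–O bond.

Step 12
Reactants: 18 9α-(tert-butyldimethylsilyloxy)-3α-(triethylsilyloxy)-10βH-furanoeremophilane
Product: 19 9α-(tert-butyldimethylsilyloxy)-10βH-furanoeremophilan-3α-ol
Conditions: HF·pyridine, pyridine, THF, 0 °C
Reagents that add atoms: none
Why: Selective cleavage of the triethylsilyl ether beside the tert-butyldimethylsilyl ether (rate difference of the two silyl groups) frees O-3 alone.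

Step 13
Reactants: 20 (E)-oct-2-enal
Product: 21 (E)-non-3-en-1-yne
Conditions: Me3SiCHN2, LiN(i-Pr)2, THF, −78 °C to rt
Reagents that add atoms: (trimethylsilyl)diazomethane, C[Si](C)(C)C=[N+]=[N-]
Why: Colvin rearrangement: addition of lithiated trimethylsilyldiazomethane, Peterson-type elimination and 1,2-shift in the alkylidene carbene give the terminal enyne with the (E)-alkene untouched.

Step 14
Reactants: 21 (E)-non-3-en-1-yne
Product: 23 (1E,3E)-1-iodo-2-methylnona-1,3-diene, via dienyldimethylalane 22 (not isolated)
Conditions: Me3Al, Cp2ZrCl2 (cat.), CH2Cl2, 0 °C to rt; then I2, THF, −30 °C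
Reagents that add atoms: trimethylaluminium, C[Al](C)C; iodine, II
Why: Negishi zirconium-catalysed carboalumination adds methyl and aluminium syn across the terminal alkyne with methyl on the internal carbon; iodinolysis with retention gives the (E)-trisubstituted alkenyl iodide.

Step 15
Reactants: 23 (1E,3E)-1-iodo-2-methylnona-1,3-diene; 24 ethyl acrylate
Product: 25 ethyl (2E,4E,6E)-5-methyldodeca-2,4,6-trienoate
Conditions: 24, Pd(OAc)2 (cat.), K2CO3, Bu4NCl, DMF, 40 °C
Reagents that add atoms: none
Why: Heck reaction of an alkenyl iodide with an acrylate under ligand-free phase-transfer conditions; syn insertion and syn β-hydride elimination give the (2E)-alkene and keep the iodide geometry.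

Step 16
Reactants: 25 ethyl (2E,4E,6E)-5-methyldodeca-2,4,6-trienoate
Product: 26 (2E,4E,6E)-5-methyldodeca-2,4,6-trienoic acid
Conditions: LiOH, THF–MeOH–H2O, rt; then dilute HCl to pH 3
Reagents that add atoms: lithium hydroxide, [Li+].[OH-]
Why: Ester saponification; the conjugated triene is stable to cold aqueous hydroxide.

Step 17
Reactants: 19 9α-(tert-butyldimethylsilyloxy)-10βH-furanoeremophilan-3α-ol; 26 (2E,4E,6E)-5-methyldodeca-2,4,6-trienoic acid
Product: 28 9α-(tert-butyldimethylsilyloxy)-10βH-furanoeremophilan-3α-yl (2E,4E,6E)-5-methyldodeca-2,4,6-trienoate, via mixed trichlorobenzoic anhydride 27 (not isolated)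
Conditions: 26, 2,4,6-trichlorobenzoyl chloride, Et3N, toluene, rt; then 19, DMAP, rt
Reagents that add atoms: none
Why: Yamaguchi esterification through the mixed anhydride and an acylpyridinium; O-3 is the only free hydroxyl and the C3–O bond is not broken, so the configuration is kept.

Step 18
Reactants: 28 9α-(tert-butyldimethylsilyloxy)-10βH-furanoeremophilan-3α-yl (2E,4E,6E)-5-methyldodeca-2,4,6-trienoate
Product: 29 9α-hydroxy-10βH-furanoeremophilan-3α-yl (2E,4E,6E)-5-methyldodeca-2,4,6-trienoate
Conditions: Bu4NF, AcOH, THF, 0 °C to rt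
Reagents that add atoms: none
Why: Buffered fluoride desilylation; neither the trienoate nor the furan is affected and the furyl carbinol is not exposed to acid.

Step 19
Reactants: 29 9α-hydroxy-10βH-furanoeremophilan-3α-yl (2E,4E,6E)-5-methyldodeca-2,4,6-trienoate
Product: 31 9β-hydroxy-10βH-furanoeremophilan-3α-yl (2E,4E,6E)-5-methyldodeca-2,4,6-trienoate, via 9β-formate 30 (not isolated)
Conditions: PPh3, DIAD, HCO2H, THF, −20 to 0 °C; then NaHCO3, MeOH–H2O, 0 °C
Reagents that add atoms: formic acid, OC=O
Why: Mitsunobu reaction: formate displaces the axial 9α-oxyphosphonium from the convex β face with inversion, giving the natural 9β configuration (9R); the formate is cleaved by bicarbonate in methanol far faster than the trienoate.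

Step 20
Reactants: 31 9β-hydroxy-10βH-furanoeremophilan-3α-yl (2E,4E,6E)-5-methyldodeca-2,4,6-trienoate
Product: 32 9β-hydroxy-8,12-dioxo-10βH-eremophil-7(11)Z-en-3α-yl (2E,4E,6E)-5-methyldodeca-2,4,6-trienoate
Conditions: VO(acac)2 (cat.), t-BuOOH, CH2Cl2, 0 °C
Reagents that add atoms: tert-butyl hydroperoxide, CC(C)(C)OO
Why: Hydroxyl-directed vanadium-catalysed oxidation of the furfuryl-type alcohol (first stage of an Achmatowicz reaction) epoxidises the furan at C7=C8 and opens it to the cis-enedione; the pyranone that normally follows would put C7=C11 at a bridgehead, so the Z keto-enal is obtained, and the trienoate, which has no directing hydroxyl, is left alone.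

Step 21
Reactants: 32 9β-hydroxy-8,12-dioxo-10βH-eremophil-7(11)Z-en-3α-yl (2E,4E,6E)-5-methyldodeca-2,4,6-trienoate
Product: 33 (3R,4R,5R,9R,10S)-9,12-dihydroxy-8-oxo-eremophil-7(11)Z-en-3-yl (2E,4E,6E)-5-methyldodeca-2,4,6-trienoate (target; may equilibrate with its 8,12-hemiketal)
Conditions: NaBH4, EtOH–CH2Cl2, −78 °C; pH 7 buffer
Reagents that add atoms: none
Why: Aldehyde-selective borohydride reduction at low temperature; the C8 ketone is conjugated and flanked by a tetrasubstituted alkene and C9, so it reacts much more slowly, and neutral work-up avoids dehydration of the Z-γ-hydroxy-enone to a furan.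

## Compound list

1 | 4-methylfuran-3-carboxylic acid | Cc1cocc1C(=O)O | starting material
2 | 4-methylfuran-3-carbonyl chloride | Cc1cocc1C(=O)Cl | intermediate
3 | (4-methylfuran-3-yl)(morpholin-4-yl)methanone | Cc1cocc1C(=O)N1CCOCC1 | intermediate
4 | [4-methyl-3-(morpholine-4-carbonyl)furan-2-yl]magnesium chloride | Cc1coc([Mg]Cl)c1C(=O)N1CCOCC1 | intermediate
5 | 4-methyl-3-(morpholine-4-carbonyl)furan-2-carbaldehyde | Cc1coc(C=O)c1C(=O)N1CCOCC1 | intermediate
6 | {2-[(1S)-1-hydroxybut-3-en-1-yl]-4-methylfuran-3-yl}(morpholin-4-yl)methanone | C=CC[C@H](O)c1occ(C)c1C(=O)N1CCOCC1 | intermediate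
7 | {2-[(1S)-1-(tert-butyldimethylsilyloxy)but-3-en-1-yl]-4-methylfuran-3-yl}(morpholin-4-yl)methanone | C=CC[C@H](O[Si](C)(C)C(C)(C)C)c1occ(C)c1C(=O)N1CCOCC1 | intermediate
8 | (E)-2-bromobut-2-ene | C/C=C(\C)Br | starting material
9 | (Z)-but-2-en-2-yllithium | C/C=C(\C)[Li] | intermediate
10 | (2E)-1-{2-[(1S)-1-(tert-butyldimethylsilyloxy)but-3-en-1-yl]-4-methylfuran-3-yl}-2-methylbut-2-en-1-one | C/C=C(\C)C(=O)c1c(C)coc1[C@H](CC=C)O[Si](C)(C)C(C)(C)C | intermediate
11 | (E)-but-2-enal (crotonaldehyde) | C/C=C/C=O | starting material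
12 | (2E,5S)-5-(tert-butyldimethylsilyloxy)-5-{4-methyl-3-[(2E)-2-methylbut-2-enoyl]furan-2-yl}pent-2-enal | C/C=C(\C)C(=O)c1c(C)coc1[C@H](C/C=C/C=O)O[Si](C)(C)C(C)(C)C | intermediate
13 | (2E)-1-{2-[(1S,2E,4E)-1-(tert-butyldimethylsilyloxy)-5-(triethylsilyloxy)penta-2,4-dien-1-yl]-4-methylfuran-3-yl}-2-methylbut-2-en-1-one | C/C=C(\C)C(=O)c1c(C)coc1[C@H](/C=C/C=C/O[Si](CC)(CC)CC)O[Si](C)(C)C(C)(C)C | intermediate
14 | 9α-(tert-butyldimethylsilyloxy)-3α-(triethylsilyloxy)-10βH-furanoeremophil-1-en-6-one | CC[Si](CC)(CC)O[C@@H]1C=C[C@@H]2[C@H](O[Si](C)(C)C(C)(C)C)c3occ(C)c3C(=O)[C@]2(C)[C@H]1C | intermediate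
15 | 9α-(tert-butyldimethylsilyloxy)-3α-(triethylsilyloxy)-10βH-furanoeremophilan-6-one | CC[Si](CC)(CC)O[C@@H]1CC[C@@H]2[C@H](O[Si](C)(C)C(C)(C)C)c3occ(C)c3C(=O)[C@]2(C)[C@H]1C | intermediate
16 | 9α-(tert-butyldimethylsilyloxy)-3α-(triethylsilyloxy)-10βH-furanoeremophilan-6-ol | CC[Si](CC)(CC)O[C@@H]1CC[C@@H]2[C@H](O[Si](C)(C)C(C)(C)C)c3occ(C)c3C(O)[C@]2(C)[C@H]1C | intermediate
17 | O-[9α-(tert-butyldimethylsilyloxy)-3α-(triethylsilyloxy)-10βH-furanoeremophilan-6-yl] S-methyl dithiocarbonate | CC[Si](CC)(CC)O[C@@H]1CC[C@@H]2[C@H](O[Si](C)(C)C(C)(C)C)c3occ(C)c3C(OC(=S)SC)[C@]2(C)[C@H]1C | intermediate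
18 | 9α-(tert-butyldimethylsilyloxy)-3α-(triethylsilyloxy)-10βH-furanoeremophilane | CC[Si](CC)(CC)O[C@@H]1CC[C@@H]2[C@H](O[Si](C)(C)C(C)(C)C)c3occ(C)c3C[C@]2(C)[C@H]1C | intermediate
19 | 9α-(tert-butyldimethylsilyloxy)-10βH-furanoeremophilan-3α-ol | O[C@@H]1CC[C@@H]2[C@H](O[Si](C)(C)C(C)(C)C)c3occ(C)c3C[C@]2(C)[C@H]1C | intermediate
20 | (E)-oct-2-enal | CCCCC/C=C/C=O | starting material
21 | (E)-non-3-en-1-yne | CCCCC/C=C/C#C | intermediate
22 | dimethyl[(1E,3E)-2-methylnona-1,3-dien-1-yl]alane | CCCCC/C=C/C(C)=C/[Al](C)C | intermediate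
23 | (1E,3E)-1-iodo-2-methylnona-1,3-diene | CCCCC/C=C/C(C)=C/I | intermediate
24 | ethyl acrylate | C=CC(=O)OCC | starting material
25 | ethyl (2E,4E,6E)-5-methyldodeca-2,4,6-trienoate | CCCCC/C=C/C(C)=C/C=C/C(=O)OCC | intermediate
26 | (2E,4E,6E)-5-methyldodeca-2,4,6-trienoic acid | CCCCC/C=C/C(C)=C/C=C/C(=O)O | intermediate
27 | (2E,4E,6E)-5-methyldodeca-2,4,6-trienoic 2,4,6-trichlorobenzoic anhydride | CCCCC/C=C/C(C)=C/C=C/C(=O)OC(=O)c1c(Cl)cc(Cl)cc1Cl | intermediate
28 | 9α-(tert-butyldimethylsilyloxy)-10βH-furanoeremophilan-3α-yl (2E,4E,6E)-5-methyldodeca-2,4,6-trienoate | CCCCC/C=C/C(C)=C/C=C/C(=O)O[C@@H]1CC[C@@H]2[C@H](O[Si](C)(C)C(C)(C)C)c3occ(C)c3C[C@]2(C)[C@H]1C | intermediate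
29 | 9α-hydroxy-10βH-furanoeremophilan-3α-yl (2E,4E,6E)-5-methyldodeca-2,4,6-trienoate | CCCCC/C=C/C(C)=C/C=C/C(=O)O[C@@H]1CC[C@@H]2[C@H](O)c3occ(C)c3C[C@]2(C)[C@H]1C | intermediate
30 | 9β-formyloxy-10βH-furanoeremophilan-3α-yl (2E,4E,6E)-5-methyldodeca-2,4,6-trienoate | CCCCC/C=C/C(C)=C/C=C/C(=O)O[C@@H]1CC[C@@H]2[C@@H](OC=O)c3occ(C)c3C[C@]2(C)[C@H]1C | intermediate
31 | 9β-hydroxy-10βH-furanoeremophilan-3α-yl (2E,4E,6E)-5-methyldodeca-2,4,6-trienoate | CCCCC/C=C/C(C)=C/C=C/C(=O)O[C@@H]1CC[C@@H]2[C@@H](O)c3occ(C)c3C[C@]2(C)[C@H]1C | intermediate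
32 | 9β-hydroxy-8,12-dioxo-10βH-eremophil-7(11)Z-en-3α-yl (2E,4E,6E)-5-methyldodeca-2,4,6-trienoate | CCCCC/C=C/C(C)=C/C=C/C(=O)O[C@@H]1CC[C@@H]2[C@@H](O)C(=O)/C(=C(/C)C=O)C[C@]2(C)[C@H]1C | intermediate
33 | (3R,4R,5R,9R,10S)-9,12-dihydroxy-8-oxo-eremophil-7(11)Z-en-3-yl (2E,4E,6E)-5-methyldodeca-2,4,6-trienoate | CCCCC/C=C/C(C)=C/C=C/C(=O)O[C@@H]1CC[C@@H]2[C@@H](O)C(=O)/C(=C(/C)CO)C[C@]2(C)[C@H]1C | target

## Step count and least certain steps

Total: 21 steps. Longest linear sequence: 17 steps (steps 1–12 and 17–21); the acid 26 is made in 4 steps (13–16).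

**Step 7 (key step).** The most likely failure is slow cycloaddition. The dienophile is substituted on both carbons, and the silyloxy donor sits on the diene terminus that must bond to the enone β-carbon, so the tether-imposed orientation runs against the polar preference. Thermal loss of the silyl dienol ether, elimination of the C9 silyloxy group during enolisation, or silylation of the furyl ketone could then overtake ring closure. A second uncertainty is how strongly C9 controls the diene face. Fallback, from 12 back to 15: NaBH4 at −78 °C reduces the aldehyde alone to allylic alcohol F1, which is converted into its methyl carbonate F2 (ClCO2Me, pyridine). Palladium-catalysed 1,4-elimination (Pd(PPh3)4, Et3N, THF, reflux) gives the oxygen-free (E)-diene F3. This diene is thermally robust and polarity-matched (its free terminus C3 is the nucleophilic end and bonds to the enone β-carbon C4); its intramolecular Diels–Alder reaction gives cycloadduct F4 with the same C4/C5/C10 relations. Allylic oxidation at C3, the only allylic methylene (CrO3·3,5-dimethylpyrazole), gives enone F5, and hydrogenation (H2, RhCl(PPh3)3) gives dione F6. NaBH4 at −78 °C reduces the unhindered C3 ketone from the axial direction to the equatorial 3α-alcohol F7, whose triethylsilyl ether is 15.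

**Step 5.** The most likely failure is incomplete addition to an amide flanked on both sides (the C8 side chain and the C13 methyl), with competing metalation at the furan C12–H. Fallback, from 7 back to 10: Cp2Zr(H)Cl reduces the tertiary amide to aldehyde F8, addition of 9 gives allylic alcohol F9 (mixture of carbinol epimers), and MnO2 oxidation gives 10.

**Step 19.** The most likely failure is E2 elimination of the axial 9α-oxyphosphonium with the anti-periplanar H-10 to a vinylfuran, or ionisation of the furylic centre. Fallback, from 29 back to 32: the inversion is postponed. Hydroxyl-directed furan opening of 29 (conditions of step 20) gives the 9α-hydroxy keto-enal F10, and the α-ketol is equilibrated through its enediol with a mild base (imidazole or Et3N) to the 9β epimer 32. The 9β epimer should be the more stable one: its hydroxyl is equatorial in the ring-B conformer that keeps C14 equatorial, whereas a 9α-hydroxyl is axial and syn to C4.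

**Step 21.** The most likely failure is hydride addition to the C8 ketone or conjugate addition to the ene-dione, and dehydration to a furan on work-up. Fallback, from 32 back to 33: Luche reduction (NaBH4, CeCl3) of both carbonyl groups gives triol F11; selective silylation of the primary allylic hydroxyl (TBSCl, imidazole) gives F12; MnO2 oxidises the allylic secondary C8 carbinol (the C9 hydroxyl is not allylic) to enone F13; buffered fluoride (Bu4NF, AcOH) gives 33.

## Further compounds

F1 | step 7 | (2E)-1-{2-[(1S,3E)-1-(tert-butyldimethylsilyloxy)-5-hydroxypent-3-en-1-yl]-4-methylfuran-3-yl}-2-methylbut-2-en-1-one | C/C=C(\C)C(=O)c1c(C)coc1[C@H](C/C=C/CO)O[Si](C)(C)C(C)(C)C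
F2 | step 7 | methyl carbonate of F1 | C/C=C(\C)C(=O)c1c(C)coc1[C@H](C/C=C/COC(=O)OC)O[Si](C)(C)C(C)(C)C
F3 | step 7 | (2E)-1-{2-[(1S,2E)-1-(tert-butyldimethylsilyloxy)penta-2,4-dien-1-yl]-4-methylfuran-3-yl}-2-methylbut-2-en-1-one | C/C=C(\C)C(=O)c1c(C)coc1[C@H](/C=C/C=C)O[Si](C)(C)C(C)(C)C
F4 | step 7 | 9α-(tert-butyldimethylsilyloxy)-10βH-furanoeremophil-1-en-6-one | C1C=C[C@@H]2[C@H](O[Si](C)(C)C(C)(C)C)c3occ(C)c3C(=O)[C@]2(C)[C@H]1C
F5 | step 7 | 9α-(tert-butyldimethylsilyloxy)-10βH-furanoeremophil-1-ene-3,6-dione | O=C1C=C[C@@H]2[C@H](O[Si](C)(C)C(C)(C)C)c3occ(C)c3C(=O)[C@]2(C)[C@H]1C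
F6 | step 7 | 9α-(tert-butyldimethylsilyloxy)-10βH-furanoeremophilane-3,6-dione | O=C1CC[C@@H]2[C@H](O[Si](C)(C)C(C)(C)C)c3occ(C)c3C(=O)[C@]2(C)[C@H]1C
F7 | step 7 | 9α-(tert-butyldimethylsilyloxy)-3α-hydroxy-10βH-furanoeremophilan-6-one | O[C@@H]1CC[C@@H]2[C@H](O[Si](C)(C)C(C)(C)C)c3occ(C)c3C(=O)[C@]2(C)[C@H]1C
F8 | step 5 | 2-[(1S)-1-(tert-butyldimethylsilyloxy)but-3-en-1-yl]-4-methylfuran-3-carbaldehyde | C=CC[C@H](O[Si](C)(C)C(C)(C)C)c1occ(C)c1C=O
F9 | step 5 | (2E)-1-{2-[(1S)-1-(tert-butyldimethylsilyloxy)but-3-en-1-yl]-4-methylfuran-3-yl}-2-methylbut-2-en-1-ol | C/C=C(\C)C(O)c1c(C)coc1[C@H](CC=C)O[Si](C)(C)C(C)(C)C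
F10 | step 19 | 9α-hydroxy-8,12-dioxo-10βH-eremophil-7(11)Z-en-3α-yl (2E,4E,6E)-5-methyldodeca-2,4,6-trienoate | CCCCC/C=C/C(C)=C/C=C/C(=O)O[C@@H]1CC[C@@H]2[C@H](O)C(=O)/C(=C(/C)C=O)C[C@]2(C)[C@H]1C
F11 | step 21 | 8,9β,12-trihydroxy-10βH-eremophil-7(11)Z-en-3α-yl (2E,4E,6E)-5-methyldodeca-2,4,6-trienoate | CCCCC/C=C/C(C)=C/C=C/C(=O)O[C@@H]1CC[C@@H]2[C@@H](O)C(O)/C(=C(/C)CO)C[C@]2(C)[C@H]1C
F12 | step 21 | 12-(tert-butyldimethylsilyloxy)-8,9β-dihydroxy-10βH-eremophil-7(11)Z-en-3α-yl (2E,4E,6E)-5-methyldodeca-2,4,6-trienoate | CCCCC/C=C/C(C)=C/C=C/C(=O)O[C@@H]1CC[C@@H]2[C@@H](O)C(O)/C(=C(/C)CO[Si](C)(C)C(C)(C)C)C[C@]2(C)[C@H]1C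
F13 | step 21 | 12-(tert-butyldimethylsilyloxy)-9β-hydroxy-8-oxo-10βH-eremophil-7(11)Z-en-3α-yl (2E,4E,6E)-5-methyldodeca-2,4,6-trienoate | CCCCC/C=C/C(C)=C/C=C/C(=O)O[C@@H]1CC[C@@H]2[C@@H](O)C(=O)/C(=C(/C)CO[Si](C)(C)C(C)(C)C)C[C@]2(C)[C@H]1C
A1 | alternative 1 | (3R,4R)-4-(tert-butyldimethylsilyloxy)-2,3-dimethylcyclohexan-1-one | O=C1CC[C@@H](O[Si](C)(C)C(C)(C)C)[C@H](C)C1C
A2 | alternative 1 | 3α-(tert-butyldimethylsilyloxy)-11,12,13-trinoreremophil-9-en-8-one | CC(C)(C)[Si](C)(C)O[C@@H]1CCC2=CC(=O)CC[C@]2(C)[C@H]1C
A3 | alternative 2 | (Z)-3-(tert-butyldimethylsilyloxy)penta-1,3-diene | C=C/C(O[Si](C)(C)C(C)(C)C)=C/C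
A4 | alternative 2 | endo cycloadduct, cis-fused 3-(tert-butyldimethylsilyloxy)-8-methoxy-4α,5β-dimethyl-10βH-decalin-2,7-diene-6,9-dione (C15 trans to C14) | C[C@@H]1C(O[Si](C)(C)C(C)(C)C)=CC[C@@H]2C(=O)C(OC)=CC(=O)[C@]12C
A5 | alternative 3 | 3-(bromomethyl)-4-methylfuran | Cc1cocc1CBr
A6 | alternative 3 | (2R,3R,4R)-4-(tert-butyldimethylsilyloxy)-2,3-dimethyl-2-[(4-methylfuran-3-yl)methyl]cyclohexan-1-one | O=C1CC[C@@H](O[Si](C)(C)C(C)(C)C)[C@H](C)[C@@]1(C)Cc1cocc1C
A7 | alternative 3 | (1S,2R,3R,4R)-4-(tert-butyldimethylsilyloxy)-2,3-dimethyl-2-[(4-methylfuran-3-yl)methyl]cyclohexane-1-carbaldehyde | O=C[C@H]1CC[C@@H](O[Si](C)(C)C(C)(C)C)[C@H](C)[C@@]1(C)Cc1cocc1C
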